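The flavanone is cut at C3–C4. C4, the aryl ketone carbon of ring C, is handled as an acyl anion in the form of a 2-aryl-1,3-dithiane, and C2, the benzylic oxygen-bearing carbon two bonds away, arrives with C3 and the phenyl ring as (S)-styrene oxide. In one operation the lithiated dithiane opens the epoxide at its CH2 end, joining ring A to the whole C2–C3 unit with the stereocentre already in place; no ring closes. The precursor is the fully substituted ring A dithiane: finished C8 side chain, MOM ether on the future O1, benzyl ether on the future 5-OH. Mitsunobu closure of O1–C2 with inversion then gives 2S.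

Key step: step 9

Remark on the chemistry: the tertiary hydroxyl of 11 is assumed to react with 9-BBN much more slowly than the vinyl group, so borane 12 is drawn with the free carbinol; any B–O bond that does form is cleaved by the aqueous NaOH of the coupling.

Step 1
Reactants: 1 5-methoxyresorcinol
Product: 2 1-methoxy-3,5-bis(methoxymethoxy)benzene
Conditions: MOMCl (2.5 equiv), i-Pr2NEt, CH2Cl2, 0 °C to rt
Reagents that add atoms: chloromethyl methyl ether, COCCl
Why: Williamson-type O-alkylation of both phenols with the reactive α-chloro ether should be clean, and MOM ethers are chosen because they are the strongest ortho-directing groups for the metalation that follows.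

Step 2
Reactants: 2 1-methoxy-3,5-bis(methoxymethoxy)benzene
Product: 4 4-methoxy-2,6-bis(methoxymethoxy)benzaldehyde, via aryllithium 3 (not isolated)
Conditions: n-BuLi, TMEDA, THF, 0 °C; DMF, −78 °C to rt; H2O
Reagents that add atoms: N,N-dimethylformamide, CN(C)C=O
Why: Directed ortho-metalation should occur at the one ring carbon flanked by two chelating OMOM groups rather than at the two carbons next to OMe, and the aryllithium is then formylated by DMF (Bouveault-type formylation).

Step 3
Reactants: 4 4-methoxy-2,6-bis(methoxymethoxy)benzaldehyde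
Product: 5 2,6-dihydroxy-4-methoxybenzaldehyde
Conditions: conc. HCl (cat.), MeOH, 50 °C
Reagents that add atoms: none
Why: Acid-catalysed methanolysis (acetal exchange) removes both MOM groups and leaves the symmetric dihydroxy aldehyde, whose two phenols are equivalent.

Step 4
Reactants: 5 2,6-dihydroxy-4-methoxybenzaldehyde
Product: 6 2-(benzyloxy)-6-hydroxy-4-methoxybenzaldehyde
Conditions: BnBr (1.0 equiv), K2CO3 (1.1 equiv), acetone, rt
Reagents that add atoms: benzyl bromide, BrCc1ccccc1
Why: Williamson etherification of a symmetric diol cannot give a regioisomer, and it should stop at the mono-ether because the remaining phenol is locked in a hydrogen bond to the aldehyde oxygen and is far less nucleophilic.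

Step 5
Reactants: 6 2-(benzyloxy)-6-hydroxy-4-methoxybenzaldehyde
Product: 7 6-(benzyloxy)-2-hydroxy-3-iodo-4-methoxybenzaldehyde
Conditions: BnMe3N·ICl2 (1.05 equiv), NaHCO3, CH2Cl2–MeOH, rt
Reagents that add atoms: benzyltrimethylammonium dichloroiodate, C[N+](C)(C)Cc1ccccc1.Cl[I-]Cl
Why: Electrophilic aromatic iodination of chelated 2-hydroxy-4,6-dialkoxyaryl carbonyl compounds with the dichloroiodate salt is known to go ortho to the free hydroxyl, here the less hindered carbon between OH and OMe, which is the future C8.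

Step 6
Reactants: 7 6-(benzyloxy)-2-hydroxy-3-iodo-4-methoxybenzaldehyde; 8 propane-1,3-dithiol
Product: 9 2-[6-(benzyloxy)-2-hydroxy-3-iodo-4-methoxyphenyl]-1,3-dithiane
Conditions: BF3·OEt2 (0.5 equiv), CH2Cl2, 0 °C
Reagents that add atoms: none
Why: Lewis-acid-catalysed dithioacetalisation of the aldehyde is placed here, before the acid-sensitive tertiary carbinol exists, and the aryl benzyl ether and aryl iodide should tolerate sub-stoichiometric BF3 at 0 °C.

Step 7
Reactants: 9 2-[6-(benzyloxy)-2-hydroxy-3-iodo-4-methoxyphenyl]-1,3-dithiane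
Product: 10 2-[6-(benzyloxy)-3-iodo-4-methoxy-2-(methoxymethoxy)phenyl]-1,3-dithiane
Conditions: MOMCl, i-Pr2NEt, CH2Cl2, 0 °C to rt
Reagents that add atoms: chloromethyl methyl ether, COCCl
Why: O-alkylation of the acidic ortho-iodophenol under amine base leaves the dithiane C–H untouched and gives an ether that is inert to alkyllithiums and can chelate lithium in the key step.

Step 8
Reactants: 10 2-[6-(benzyloxy)-3-iodo-4-methoxy-2-(methoxymethoxy)phenyl]-1,3-dithiane; 11 2-methylbut-3-en-2-ol
Product: 13 2-[6-(benzyloxy)-3-(3-hydroxy-3-methylbutyl)-4-methoxy-2-(methoxymethoxy)phenyl]-1,3-dithiane, via alkylborane 12 (not isolated)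
Conditions: 11, 9-BBN, THF, 0 °C to rt; then 10, PdCl2(dppf) (5 mol %), 3 M aq NaOH, THF, 65 °C
Reagents that add atoms: none
Why: Anti-Markovnikov hydroboration of the vinyl group followed by B-alkyl Suzuki–Miyaura coupling installs the saturated chain directly, so no hydrogenation has to be run in the presence of the benzyl ether or sulfur, and the bidentate dppf ligand should suppress β-hydride elimination at the hindered aryl–palladium intermediate.

Step 9
Reactants: 13 2-[6-(benzyloxy)-3-(3-hydroxy-3-methylbutyl)-4-methoxy-2-(methoxymethoxy)phenyl]-1,3-dithiane; 14 (S)-styrene oxide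
Product: 16 (1R)-2-{2-[6-(benzyloxy)-3-(3-hydroxy-3-methylbutyl)-4-methoxy-2-(methoxymethoxy)phenyl]-1,3-dithian-2-yl}-1-phenylethan-1-ol, via dilithio dithiane 15 (not isolated)
Conditions: n-BuLi (2.05 equiv), THF, −78 to −20 °C; then 14 (1.3 equiv), −20 °C to rt; H2O
Reagents that add atoms: none
Why: Two equivalents of n-BuLi remove first the tertiary hydroxyl proton and then the dithiane C2–H, and the resulting sulfur-stabilised benzylic carbanion attacks the unsubstituted carbon of the lithium-coordinated epoxide by SN2, forming the C3–C4 bond. The closest known reaction type is the Corey–Seebach alkylation of 2-aryl-2-lithio-1,3-dithianes with terminal epoxides. No ring is closed. No stereocentre is created: the carbinol carbon keeps the configuration of the epoxide CH, whose C–O bond is never broken, and its descriptor changes from S to R only because the CIP ranking of CH2 and phenyl is reversed. The step needs terminal rather than benzylic attack, which the bulk of the tertiary carbanion and the absence of any strong Lewis acid secure, and it needs metalation at the dithiane rather than at the benzylic ether CH2, which the far higher acidity of the dithiane proton, lithium chelation by the ortho OMOM group and the low temperature secure.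

Step 10
Reactants: 16 (1R)-2-{2-[6-(benzyloxy)-3-(3-hydroxy-3-methylbutyl)-4-methoxy-2-(methoxymethoxy)phenyl]-1,3-dithian-2-yl}-1-phenylethan-1-ol
Product: 17 3-(benzyloxy)-2-{2-[(2R)-2-hydroxy-2-phenylethyl]-1,3-dithian-2-yl}-6-(3-hydroxy-3-methylbutyl)-5-methoxyphenol
Conditions: HCl (0.5 M in MeOH), THF, 0 °C to rt
Reagents that add atoms: none
Why: Dilute methanolic HCl cleaves the aryl MOM acetal by acetal exchange at a temperature at which neither the tertiary nor the benzylic carbinol should ionise, while the dithiane and benzyl ether are inert.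

Step 11
Reactants: 17 3-(benzyloxy)-2-{2-[(2R)-2-hydroxy-2-phenylethyl]-1,3-dithian-2-yl}-6-(3-hydroxy-3-methylbutyl)-5-methoxyphenol
Product: 18 (2S)-5-(benzyloxy)-8-(3-hydroxy-3-methylbutyl)-7-methoxy-2-phenylspiro[chromane-4,2'-[1,3]dithiane]
Conditions: PPh3, DIAD, THF, 0 °C to rt
Reagents that add atoms: none
Why: Intramolecular Mitsunobu etherification (6-exo-tet attack of the phenoxide on the alkoxyphosphonium carbon) closes ring C through O1–C2 with SN2 inversion, turning the R carbinol into the 2S centre, while the tertiary alcohol cannot be activated and the dithiane removes the carbonyl that would otherwise allow elimination to a chalcone.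

Step 12
Reactants: 18 (2S)-5-(benzyloxy)-8-(3-hydroxy-3-methylbutyl)-7-methoxy-2-phenylspiro[chromane-4,2'-[1,3]dithiane]
Product: 19 (2S)-5-(benzyloxy)-8-(3-hydroxy-3-methylbutyl)-7-methoxy-2-phenylchroman-4-one
Conditions: MeI (excess), CaCO3, MeCN–H2O (4:1), 45 °C
Reagents that add atoms: water, O
Why: Alkylative dithiane hydrolysis (S-methylation, opening to an aryl-stabilised thionium ion, capture by water) unmasks the C4 ketone under neutral, non-oxidising conditions that should neither halogenate the electron-rich ring A nor epimerise C2.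

Step 13
Reactants: 19 (2S)-5-(benzyloxy)-8-(3-hydroxy-3-methylbutyl)-7-methoxy-2-phenylchroman-4-one
Product: 20 (2S)-5-hydroxy-8-(3-hydroxy-3-methylbutyl)-7-methoxy-2-phenylchroman-4-one (CNP0160063.1)
Conditions: H2 (1 atm), Pd/C (10 wt % palladium on carbon), EtOAc, rt
Reagents that add atoms: none
Why: Catalytic hydrogenolysis of the aryl benzyl ether, possible now that sulfur is gone, frees the 5-OH and should be stopped after uptake of one equivalent of hydrogen so that the benzylic C2–O1 bond is kept.

Compound list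
1 | 5-methoxyresorcinol | COc1cc(O)cc(O)c1 | starting material
2 | 1-methoxy-3,5-bis(methoxymethoxy)benzene | COCOc1cc(OC)cc(OCOC)c1 | intermediate
3 | [4-methoxy-2,6-bis(methoxymethoxy)phenyl]lithium (not isolated) | [Li]c1c(OCOC)cc(OC)cc1OCOC | intermediate
4 | 4-methoxy-2,6-bis(methoxymethoxy)benzaldehyde | COCOc1cc(OC)cc(OCOC)c1C=O | intermediate
5 | 2,6-dihydroxy-4-methoxybenzaldehyde | COc1cc(O)c(C=O)c(O)c1 | intermediate
6 | 2-(benzyloxy)-6-hydroxy-4-methoxybenzaldehyde | COc1cc(O)c(C=O)c(OCc2ccccc2)c1 | intermediate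
7 | 6-(benzyloxy)-2-hydroxy-3-iodo-4-methoxybenzaldehyde | COc1cc(OCc2ccccc2)c(C=O)c(O)c1I | intermediate
8 | propane-1,3-dithiol | SCCCS | starting material
9 | 2-[6-(benzyloxy)-2-hydroxy-3-iodo-4-methoxyphenyl]-1,3-dithiane | COc1cc(OCc2ccccc2)c(C2SCCCS2)c(O)c1I | intermediate
10 | 2-[6-(benzyloxy)-3-iodo-4-methoxy-2-(methoxymethoxy)phenyl]-1,3-dithiane | COc1cc(OCc2ccccc2)c(C2SCCCS2)c(OCOC)c1I | intermediate
11 | 2-methylbut-3-en-2-ol | C=CC(C)(C)O | starting material
12 | 9-(3-hydroxy-3-methylbutyl)-9-borabicyclo[3.3.1]nonane (not isolated) | CC(C)(O)CCB1C2CCCC1CCC2 | intermediate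
13 | 2-[6-(benzyloxy)-3-(3-hydroxy-3-methylbutyl)-4-methoxy-2-(methoxymethoxy)phenyl]-1,3-dithiane | COc1cc(OCc2ccccc2)c(C2SCCCS2)c(OCOC)c1CCC(C)(C)O | intermediate
14 | (S)-styrene oxide | C1O[C@H]1c1ccccc1 | starting material
15 | dilithio derivative of 13: lithium on dithiane C2 and on the tertiary oxygen (not isolated) | [Li]C1(SCCCS1)c1c(OCc2ccccc2)cc(OC)c(CCC(C)(C)O[Li])c1OCOC | intermediate
16 | (1R)-2-{2-[6-(benzyloxy)-3-(3-hydroxy-3-methylbutyl)-4-methoxy-2-(methoxymethoxy)phenyl]-1,3-dithian-2-yl}-1-phenylethan-1-ol | COc1cc(OCc2ccccc2)c(C2(C[C@@H](O)c3ccccc3)SCCCS2)c(OCOC)c1CCC(C)(C)O | intermediate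
17 | 3-(benzyloxy)-2-{2-[(2R)-2-hydroxy-2-phenylethyl]-1,3-dithian-2-yl}-6-(3-hydroxy-3-methylbutyl)-5-methoxyphenol | COc1cc(OCc2ccccc2)c(C2(C[C@@H](O)c3ccccc3)SCCCS2)c(O)c1CCC(C)(C)O | intermediate
18 | (2S)-5-(benzyloxy)-8-(3-hydroxy-3-methylbutyl)-7-methoxy-2-phenylspiro[chromane-4,2'-[1,3]dithiane] | COc1cc(OCc3ccccc3)c2c(c1CCC(C)(C)O)O[C@H](c1ccccc1)CC21SCCCS1 | intermediate
19 | (2S)-5-(benzyloxy)-8-(3-hydroxy-3-methylbutyl)-7-methoxy-2-phenylchroman-4-one | COc1cc(OCc3ccccc3)c2c(c1CCC(C)(C)O)O[C@H](c1ccccc1)CC2=O | intermediate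
20 | (2S)-5-hydroxy-8-(3-hydroxy-3-methylbutyl)-7-methoxy-2-phenylchroman-4-one (CNP0160063.1) | COc1cc(O)c2c(c1CCC(C)(C)O)O[C@H](c1ccccc1)CC2=O | target

Total step count: 13. Longest linear sequence: 13 steps (1 to 20); compounds 8, 11 and 14 are purchased.

Steps most likely to fail

Step 9. The carbanion is tertiary, benzylic and flanked by two ortho substituents, so carbon–carbon bond formation with the epoxide may be too slow. Proton return, metalation of the benzylic ether or opening at the benzylic epoxide carbon may then take over. The fallback gives up the chiral-pool coupling and sets C2 by catalysis. It sets out from 13, whose lithiated form (n-BuLi, THF) would be quenched with the small electrophile MeI to give 2-[6-(benzyloxy)-3-(3-hydroxy-3-methylbutyl)-4-methoxy-2-(methoxymethoxy)phenyl]-2-methyl-1,3-dithiane F1. MeI/CaCO3 in aqueous MeCN would unmask the methyl ketone 1-[6-(benzyloxy)-3-(3-hydroxy-3-methylbutyl)-4-methoxy-2-(methoxymethoxy)phenyl]ethan-1-one F2. Condensation with DMF dimethyl acetal would give the enaminone (2E)-1-[6-(benzyloxy)-3-(3-hydroxy-3-methylbutyl)-4-methoxy-2-(methoxymethoxy)phenyl]-3-(dimethylamino)prop-2-en-1-one F3. Dilute HCl in MeOH would remove the MOM group and close the pyranone ring with loss of dimethylamine to give 5-(benzyloxy)-8-(3-hydroxy-3-methylbutyl)-7-methoxy-4H-chromen-4-one F4. Asymmetric conjugate addition of phenylboronic acid (Pd(OCOCF3)2, the tert-butyl-PyOX enantiomer that leads to the 2S product, NH4PF6, H2O, 1,2-dichloroethane, 60 °C) would then give 19, where the route is rejoined before step 13.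

Step 11. The phenol is flanked on both sides and the activated carbon is benzylic, so attack on the bulky alkoxyphosphonium ion may be slow enough for ionisation (erosion of enantiopurity) or E2 loss to a styrene to compete. The fallback replaces the single Mitsunobu inversion by two separate SN2 inversions with a small leaving group, and therefore starts from the enantiomeric epoxide. Compound 13 would be coupled with commercially available (R)-styrene oxide under the conditions of step 9 to give (1S)-2-{2-[6-(benzyloxy)-3-(3-hydroxy-3-methylbutyl)-4-methoxy-2-(methoxymethoxy)phenyl]-1,3-dithian-2-yl}-1-phenylethan-1-ol F5. The MOM group would be removed as in step 10 to give 3-(benzyloxy)-2-{2-[(2S)-2-hydroxy-2-phenylethyl]-1,3-dithian-2-yl}-6-(3-hydroxy-3-methylbutyl)-5-methoxyphenol F6. Appel reaction (PPh3, CCl4, CH2Cl2) would convert the secondary carbinol with inversion into 3-(benzyloxy)-2-{2-[(2R)-2-chloro-2-phenylethyl]-1,3-dithian-2-yl}-6-(3-hydroxy-3-methylbutyl)-5-methoxyphenol F7. The phenoxide (K2CO3, DMF) would then displace chloride with a second inversion (intramolecular Williamson etherification) to give 18.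

Step 8. Sulfur coordination may deactivate the palladium catalyst, or transmetalation and reductive elimination at the doubly ortho-substituted aryl–palladium species may be slow enough for protodeiodination to win. The fallback moves the carbon–carbon coupling to a point before sulfur is introduced and changes it to a Heck reaction. From 7, Heck coupling with 11 (Pd(OAc)2, n-Bu4NCl, NaHCO3, DMF, 80 °C) would give 6-(benzyloxy)-2-hydroxy-3-[(1E)-3-hydroxy-3-methylbut-1-en-1-yl]-4-methoxybenzaldehyde F8. Homogeneous hydrogenation (H2, RhCl(PPh3)3, benzene–EtOH), which spares the benzyl ether and the aldehyde, would give 6-(benzyloxy)-2-hydroxy-3-(3-hydroxy-3-methylbutyl)-4-methoxybenzaldehyde F9. Dithioacetalisation with 8 under the mild Lewis acid MgBr2·OEt2, chosen so that the tertiary carbinol does not ionise, would give 2-[6-(benzyloxy)-2-hydroxy-3-(3-hydroxy-3-methylbutyl)-4-methoxyphenyl]-1,3-dithiane F10. MOMCl/i-Pr2NEt would then give 13.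

Further compounds
F1 | step 9 | 2-[6-(benzyloxy)-3-(3-hydroxy-3-methylbutyl)-4-methoxy-2-(methoxymethoxy)phenyl]-2-methyl-1,3-dithiane | COc1cc(OCc2ccccc2)c(C2(C)SCCCS2)c(OCOC)c1CCC(C)(C)O
F2 | step 9 | 1-[6-(benzyloxy)-3-(3-hydroxy-3-methylbutyl)-4-methoxy-2-(methoxymethoxy)phenyl]ethan-1-one | COc1cc(OCc2ccccc2)c(C(C)=O)c(OCOC)c1CCC(C)(C)O
F3 | step 9 | (2E)-1-[6-(benzyloxy)-3-(3-hydroxy-3-methylbutyl)-4-methoxy-2-(methoxymethoxy)phenyl]-3-(dimethylamino)prop-2-en-1-one | COc1cc(OCc2ccccc2)c(C(=O)/C=C/N(C)C)c(OCOC)c1CCC(C)(C)O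
F4 | step 9 | 5-(benzyloxy)-8-(3-hydroxy-3-methylbutyl)-7-methoxy-4H-chromen-4-one | COc1cc(OCc3ccccc3)c2c(=O)ccoc2c1CCC(C)(C)O
F5 | step 11 | (1S)-2-{2-[6-(benzyloxy)-3-(3-hydroxy-3-methylbutyl)-4-methoxy-2-(methoxymethoxy)phenyl]-1,3-dithian-2-yl}-1-phenylethan-1-ol | COc1cc(OCc2ccccc2)c(C2(C[C@H](O)c3ccccc3)SCCCS2)c(OCOC)c1CCC(C)(C)O
F6 | step 11 | 3-(benzyloxy)-2-{2-[(2S)-2-hydroxy-2-phenylethyl]-1,3-dithian-2-yl}-6-(3-hydroxy-3-methylbutyl)-5-methoxyphenol | COc1cc(OCc2ccccc2)c(C2(C[C@H](O)c3ccccc3)SCCCS2)c(O)c1CCC(C)(C)O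
F7 | step 11 | 3-(benzyloxy)-2-{2-[(2R)-2-chloro-2-phenylethyl]-1,3-dithian-2-yl}-6-(3-hydroxy-3-methylbutyl)-5-methoxyphenol | COc1cc(OCc2ccccc2)c(C2(C[C@@H](Cl)c3ccccc3)SCCCS2)c(O)c1CCC(C)(C)O
F8 | step 8 | 6-(benzyloxy)-2-hydroxy-3-[(1E)-3-hydroxy-3-methylbut-1-en-1-yl]-4-methoxybenzaldehyde | COc1cc(OCc2ccccc2)c(C=O)c(O)c1/C=C/C(C)(C)O
F9 | step 8 | 6-(benzyloxy)-2-hydroxy-3-(3-hydroxy-3-methylbutyl)-4-methoxybenzaldehyde | COc1cc(OCc2ccccc2)c(C=O)c(O)c1CCC(C)(C)O
F10 | step 8 | 2-[6-(benzyloxy)-2-hydroxy-3-(3-hydroxy-3-methylbutyl)-4-methoxyphenyl]-1,3-dithiane | COc1cc(OCc2ccccc2)c(C2SCCCS2)c(O)c1CCC(C)(C)O
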